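The synthesis rests on disconnecting the ring oxygen of ring D. The only stereocentre is the lactol carbon O–CH(OH) of ring D, which sits on ring B beside the diaryl ether oxygen and epimerises through its open formyl acid form. It is therefore carried as carbinol carbon C2 of a benzocyclobutenone fused to ring B, where it can neither enolise nor ionise. One peracid oxygen insertion between ketone carbon C1 and C2 forms both C–O bonds of that ring oxygen and closes ring D with retention. The precursor is an (R)-2-benzyloxybenzocyclobutenone with all three ring B oxygens capped: two as 4-methoxybenzyl ethers, the one beside C2 as the ring A aryl ether.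

Key step: step 14

Remark (labels): ring A is the formyl/methoxy/methyl arene, ring B the other arene, ring C the seven-membered lactone and ring D the lactol lactone. In the four-membered-ring series C1 is the ketal or ketone carbon, C2 the carbinol carbon and C3 to C6 the arene positions counted from the C2 side. In the phthalide series C1 is the carbonyl, C3 the acetal carbon and C4 to C7 are counted from C3. PMB = 4-methoxybenzyl.

Remark (order of events): ring A is attached to O–C3 before the ring expansion. A free phenoxide ortho to the acyloxy acetal carbon would expel the lactone carboxylate (ortho-quinone methide) and racemise ring D. The ring A formyl group is held as CH2OH while peracid is present.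

Remark (handling): after step 5 nothing is heated above 40 °C or exposed to UV light, because 4π ring opening would erase C2. The final lactol is assumed to keep its configuration only in cold, neutral, aprotic media.

Step 1
Reactants: 1 5-bromoresorcinol
Product: 2 1-bromo-3,5-bis(PMB-oxy)benzene
Conditions: PMBCl, K2CO3, DMF, 60 °C
Reagents that add atoms: 4-methoxybenzyl chloride, COc1ccc(CCl)cc1
Why: Williamson ether synthesis caps both phenol oxygens, and the aryl bromide is inert to carbonate.

Step 2
Reactants: 2 1-bromo-3,5-bis(PMB-oxy)benzene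
Product: 3 1,2-dibromo-3,5-bis(PMB-oxy)benzene
Conditions: NBS, MeCN, 0 °C
Reagents that add atoms: N-bromosuccinimide, O=C1CCC(=O)N1Br
Why: Electrophilic aromatic bromination should go ortho to one ether oxygen and para to the other, the site between the two bulky ethers being shielded, which gives the ortho-dibromide needed for aryne release.

Step 3
Reactants: 3 1,2-dibromo-3,5-bis(PMB-oxy)benzene; 4 1,1,2-tris(trimethylsilyloxy)ethene
Product: 7 rac-1,1-dimethoxy-4,6-bis(PMB-oxy)benzocyclobuten-2-ol, via aryne 5 (not isolated), via tris-silyl cycloadduct 6 (not isolated)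
Conditions: n-BuLi, THF, −78 → −20 °C; solvent switch; CSA (cat.), HC(OMe)3, MeOH, rt
Reagents that add atoms: methanol, CO; trimethyl orthoformate, COC(OC)OC
Why: Bromine–lithium exchange and loss of LiBr give aryne 5, whose flanking ether oxygen steers the nucleophilic CH(OTMS) carbon of the ketene silyl acetal to the remote aryne carbon (stepwise aryne [2+2] cycloaddition), so the bis-oxygenated carbon ends next to that ether, and acid methanolysis then exchanges the silyl groups for a free carbinol and a symmetric dimethyl ketal.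

Step 4
Reactants: 7 rac-1,1-dimethoxy-4,6-bis(PMB-oxy)benzocyclobuten-2-ol
Product: 8 1,1-dimethoxy-4,6-bis(PMB-oxy)benzocyclobuten-2-one
Conditions: Dess–Martin periodinane, CH2Cl2, 0 °C → rt
Reagents that add atoms: none
Why: Dess–Martin oxidation of a secondary benzylic alcohol runs without base and so avoids alkoxide-triggered opening of the four-membered ring.

Step 5
Reactants: 8 1,1-dimethoxy-4,6-bis(PMB-oxy)benzocyclobuten-2-one
Product: 9 (R)-1,1-dimethoxy-4,6-bis(PMB-oxy)benzocyclobuten-2-ol
Conditions: RuCl(p-cymene)[(S,S)-TsDPEN] (1 mol %), HCO2H/Et3N 5:2, CH2Cl2, rt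
Reagents that add atoms: none
Why: Noyori asymmetric transfer hydrogenation of an aryl ketone flanked by a quaternary carbon, in which the (S,S) catalyst should deliver hydride to the face that lets ring B lie under the cymene ligand (CH/π contact), the sense that gives (S)-1-indanol and is here named R because the ketal carbon outranks the arene carbon.

Step 6
Reactants: 9 (R)-1,1-dimethoxy-4,6-bis(PMB-oxy)benzocyclobuten-2-ol
Product: 10 (R)-2-benzyloxy-1,1-dimethoxy-4,6-bis(PMB-oxy)benzocyclobutene
Conditions: BnBr, Ag2O, n-Bu4NI (cat.), CH2Cl2, rt, dark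
Reagents that add atoms: benzyl bromide, BrCc1ccccc1
Why: Silver-oxide-promoted Williamson-type benzylation activates the halide instead of forming a free alkoxide, which would open the benzocyclobutenol, and it leaves the C2–O bond and hence the configuration untouched.

Step 7
Reactants: 10 (R)-2-benzyloxy-1,1-dimethoxy-4,6-bis(PMB-oxy)benzocyclobutene
Product: 11 (R)-2-benzyloxy-3-bromo-1,1-dimethoxy-4,6-bis(PMB-oxy)benzocyclobutene
Conditions: NBS, MeCN, −20 → 0 °C, dark
Reagents that add atoms: N-bromosuccinimide, O=C1CCC(=O)N1Br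
Why: Electrophilic aromatic bromination should take C3, which is para to O–C6 and ortho to O–C4, because the only other free site, C5, is walled in by two PMB-oxy groups.

Step 8
Reactants: 11 (R)-2-benzyloxy-3-bromo-1,1-dimethoxy-4,6-bis(PMB-oxy)benzocyclobutene
Product: 14 (R)-2-benzyloxy-1,1-dimethoxy-4,6-bis(PMB-oxy)benzocyclobuten-3-ol, via aryllithium 12 (not isolated), via dimethyl boronate 13 (not isolated)
Conditions: n-BuLi, THF, −78 °C; B(OMe)3, −78 → 0 °C; 30 % H2O2, 0 °C
Reagents that add atoms: hydrogen peroxide, OO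
Why: Bromine–lithium exchange, borylation and peroxide oxidation (1,2-aryl shift from boron to oxygen) turn C3–Br into C3–OH at a fixed position, and C2 has no acidic or ionisable bond under these conditions.

Step 9
Reactants: 15 1-fluoro-3-methoxy-5-methylbenzene
Product: 17 2-fluoro-6-methoxy-4-methylbenzaldehyde, via aryllithium 16 (not isolated)
Conditions: n-BuLi, THF, −78 °C; DMF; H2O
Reagents that add atoms: N,N-dimethylformamide, CN(C)C=O
Why: Directed ortho-metalation removes the most acidic ring hydrogen, the one between fluorine and methoxy, and formylation with DMF follows.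

Step 10
Reactants: 17 2-fluoro-6-methoxy-4-methylbenzaldehyde
Product: 18 2-(dimethoxymethyl)-1-fluoro-3-methoxy-5-methylbenzene
Conditions: HC(OMe)3, TsOH (cat.), MeOH, rt
Reagents that add atoms: trimethyl orthoformate, COC(OC)OC
Why: Acid-catalysed acetalisation driven by orthoformate masks the aldehyde against the second organolithium step.

Step 11
Reactants: 18 2-(dimethoxymethyl)-1-fluoro-3-methoxy-5-methylbenzene
Product: 21 allyl 2-fluoro-3-formyl-4-methoxy-6-methylbenzoate, via aryllithium 19 (not isolated), via acetal ester 20 (not isolated)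
Conditions: s-BuLi, TMEDA, THF, −78 °C; cannulate into ClCO2CH2CH=CH2, −78 °C; 1 M HCl, THF, rt
Reagents that add atoms: allyl chloroformate, C=CCOC(=O)Cl; water, O
Why: A second directed ortho-metalation takes the only hydrogen left next to fluorine, inverse addition to the chloroformate stops acylation at the ester, and the acidic work-up hydrolyses the acetal.

Step 12
Reactants: 14 (R)-2-benzyloxy-1,1-dimethoxy-4,6-bis(PMB-oxy)benzocyclobuten-3-ol; 21 allyl 2-fluoro-3-formyl-4-methoxy-6-methylbenzoate
Product: 22 allyl 2-[(R)-2-benzyloxy-1,1-dimethoxy-4,6-bis(PMB-oxy)benzocyclobuten-3-yloxy]-3-formyl-4-methoxy-6-methylbenzoate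
Conditions: Cs2CO3, DMF, rt → 40 °C
Reagents that add atoms: none
Why: Nucleophilic aromatic substitution (addition–elimination) displaces a fluoride activated by an ortho formyl and an ortho ester group, and while C2 is locked in the four-membered ring the neighbouring phenoxide has no leaving group to expel, so the configuration holds.

Step 13
Reactants: 22 allyl 2-[(R)-2-benzyloxy-1,1-dimethoxy-4,6-bis(PMB-oxy)benzocyclobuten-3-yloxy]-3-formyl-4-methoxy-6-methylbenzoate
Product: 24 allyl 2-[(R)-2-benzyloxy-1-oxo-4,6-bis(PMB-oxy)benzocyclobuten-3-yloxy]-3-(hydroxymethyl)-4-methoxy-6-methylbenzoate, via benzylic alcohol ketal 23 (not isolated)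
Conditions: NaBH4, THF/MeOH, 0 °C; then 1 M HCl to pH 1, rt
Reagents that add atoms: water, O
Why: Borohydride reduction masks the aldehyde against peracid, and the acid quench destroys residual hydride and then hydrolyses the ketal through an oxocarbenium ion stabilised by the ortho and para ether oxygens, while C2 cannot epimerise because its enol would be a benzocyclobutadiene.

Step 14
Reactants: 24 allyl 2-[(R)-2-benzyloxy-1-oxo-4,6-bis(PMB-oxy)benzocyclobuten-3-yloxy]-3-(hydroxymethyl)-4-methoxy-6-methylbenzoate
Product: 26 allyl 2-[(S)-3-benzyloxy-1-oxo-5,7-bis(PMB-oxy)-1,3-dihydroisobenzofuran-4-yloxy]-3-(hydroxymethyl)-4-methoxy-6-methylbenzoate, via Criegee adduct 25 (not isolated)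
Conditions: mCPBA, Na2HPO4, CH2Cl2, 0 °C
Reagents that add atoms: 3-chloroperbenzoic acid, O=C(OO)c1cccc(Cl)c1
Why: The peracid adds to the strained C1 ketone to give Criegee adduct 25, and the C1–C2 bond then shifts to the proximal peroxide oxygen as 3-chlorobenzoate leaves, so that oxygen ends up between C1 and C2. This is a Baeyer–Villiger oxidation of a cyclobutanone to a γ-lactone, a reaction type in which α-alkoxy carbons are known to migrate preferentially. Ring D is closed by expansion of the four-membered ring (a 1,2-shift from carbon to oxygen) and not by a cyclisation, and both C–O bonds of its ring oxygen arise here. The acetal stereocentre is the former carbinol carbon, and since the shift is suprafacial the (R)-C2 set in step 5 becomes (S)-C3, the descriptor changing through priorities only. The step needs C2 to migrate in place of the arene carbon attached to C1, which the benzyloxy lone pair and the benzylic position favour by stabilising positive charge at C2, while the ring fusion holds C1 in the plane of ring B so that the arene π system cannot bridge to oxygen. Chemoselectivity rests on strain-accelerated addition at 0 °C, on the phosphate buffer that shields the new acyloxy acetal from acid, and on the absence of a formyl group.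

Step 15
Reactants: 26 allyl 2-[(S)-3-benzyloxy-1-oxo-5,7-bis(PMB-oxy)-1,3-dihydroisobenzofuran-4-yloxy]-3-(hydroxymethyl)-4-methoxy-6-methylbenzoate
Product: 27 allyl 2-[(S)-3-benzyloxy-1-oxo-5,7-bis(PMB-oxy)-1,3-dihydroisobenzofuran-4-yloxy]-3-formyl-4-methoxy-6-methylbenzoate
Conditions: MnO2 (activated), CH2Cl2, rt
Reagents that add atoms: none
Why: Benzylic alcohol oxidation on neutral MnO2 restores the formyl group and leaves the acetal, the PMB ethers and the allyl ester alone.

Step 16
Reactants: 27 allyl 2-[(S)-3-benzyloxy-1-oxo-5,7-bis(PMB-oxy)-1,3-dihydroisobenzofuran-4-yloxy]-3-formyl-4-methoxy-6-methylbenzoate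
Product: 28 allyl 2-[(S)-3-benzyloxy-5,7-dihydroxy-1-oxo-1,3-dihydroisobenzofuran-4-yloxy]-3-formyl-4-methoxy-6-methylbenzoate
Conditions: DDQ, CH2Cl2/pH 7 phosphate buffer, 0 °C → rt
Reagents that add atoms: none
Why: Oxidative PMB cleavage (hydride abstraction from the electron-rich benzylic CH2, then hydrolysis) spares the plain benzyl acetal, and the phenols freed at C5 and C7 are meta to the acetal-bearing carbon and so cannot push out the lactone carboxylate.

Step 17
Reactants: 28 allyl 2-[(S)-3-benzyloxy-5,7-dihydroxy-1-oxo-1,3-dihydroisobenzofuran-4-yloxy]-3-formyl-4-methoxy-6-methylbenzoate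
Product: 29 2-[(S)-3-benzyloxy-5,7-dihydroxy-1-oxo-1,3-dihydroisobenzofuran-4-yloxy]-3-formyl-4-methoxy-6-methylbenzoic acid
Conditions: Pd(PPh3)4 (5 mol %), PhNHMe, THF, rt
Reagents that add atoms: none
Why: In this Tsuji–Trost deallylation zerovalent palladium ionises the allyl ester and the weakly basic aniline traps the π-allyl unit, so the acid is released without hydroxide, strong acid or phenoxide formation.

Step 18
Reactants: 29 2-[(S)-3-benzyloxy-5,7-dihydroxy-1-oxo-1,3-dihydroisobenzofuran-4-yloxy]-3-formyl-4-methoxy-6-methylbenzoic acid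
Product: 30 (S)-O-benzyl lactol ether of the target (rings A to D complete)
Conditions: DCC, CH2Cl2 (high dilution), 0 °C → rt
Reagents that add atoms: none
Why: Carbodiimide lactonisation of a 2-(2-hydroxyphenoxy)benzoic acid is the usual closure of the seven-membered depsidone ring, only O–C5 can reach the activated carboxyl, and the base-free medium suppresses Smiles rearrangement.

Step 19
Reactants: 30 (S)-O-benzyl lactol ether of the target
Product: 31 target CNP0216483.1, (S)-lactol
Conditions: H2 (1 atm), Pd/C, dry EtOAc, 0 °C; filter, evaporate cold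
Reagents that add atoms: none
Why: Catalytic hydrogenolysis breaks the O–CH2Ph bond and no bond at the acetal carbon, so the (S)-lactol should be released with its configuration, while the neutral, dry, cold medium slows ring–chain tautomerism and spares the formyl group.

Compound list
1 | 5-bromoresorcinol | Oc1cc(O)cc(Br)c1 | starting material
2 | 1-bromo-3,5-bis(PMB-oxy)benzene | COc1ccc(COc2cc(Br)cc(OCc3ccc(OC)cc3)c2)cc1 | intermediate
3 | 1,2-dibromo-3,5-bis(PMB-oxy)benzene | COc1ccc(COc2cc(Br)c(Br)c(OCc3ccc(OC)cc3)c2)cc1 | intermediate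
4 | 1,1,2-tris(trimethylsilyloxy)ethene | C[Si](C)(C)OC=C(O[Si](C)(C)C)O[Si](C)(C)C | starting material
5 | 3,5-bis(PMB-oxy)benzyne | COc1ccc(COC2=CC(OCc3ccc(OC)cc3)=CC#C2)cc1 | intermediate
6 | rac-1,1,2-tris(trimethylsilyloxy)-4,6-bis(PMB-oxy)benzocyclobutene | C[Si](C)(C)OC1c2cc(OCc3ccc(OC)cc3)cc(OCc3ccc(OC)cc3)c2C1(O[Si](C)(C)C)O[Si](C)(C)C | intermediate
7 | rac-1,1-dimethoxy-4,6-bis(PMB-oxy)benzocyclobuten-2-ol | COC1(OC)C(O)c2cc(OCc3ccc(OC)cc3)cc(OCc3ccc(OC)cc3)c21 | intermediate
8 | 1,1-dimethoxy-4,6-bis(PMB-oxy)benzocyclobuten-2-one | COC1(OC)C(=O)c2cc(OCc3ccc(OC)cc3)cc(OCc3ccc(OC)cc3)c21 | intermediate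
9 | (R)-1,1-dimethoxy-4,6-bis(PMB-oxy)benzocyclobuten-2-ol | COC1(OC)[C@H](O)c2cc(OCc3ccc(OC)cc3)cc(OCc3ccc(OC)cc3)c21 | intermediate
10 | (R)-2-benzyloxy-1,1-dimethoxy-4,6-bis(PMB-oxy)benzocyclobutene | COC1(OC)[C@H](OCc2ccccc2)c2cc(OCc3ccc(OC)cc3)cc(OCc3ccc(OC)cc3)c21 | intermediate
11 | (R)-2-benzyloxy-3-bromo-1,1-dimethoxy-4,6-bis(PMB-oxy)benzocyclobutene | COC1(OC)[C@H](OCc2ccccc2)c2c(Br)c(OCc3ccc(OC)cc3)cc(OCc3ccc(OC)cc3)c21 | intermediate
12 | C3 aryllithium from 11 | COC1(OC)[C@H](OCc2ccccc2)c2c([Li])c(OCc3ccc(OC)cc3)cc(OCc3ccc(OC)cc3)c21 | intermediate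
13 | C3 dimethyl boronate | COC1(OC)[C@H](OCc2ccccc2)c2c(B(OC)OC)c(OCc3ccc(OC)cc3)cc(OCc3ccc(OC)cc3)c21 | intermediate
14 | (R)-2-benzyloxy-1,1-dimethoxy-4,6-bis(PMB-oxy)benzocyclobuten-3-ol | COC1(OC)[C@H](OCc2ccccc2)c2c(O)c(OCc3ccc(OC)cc3)cc(OCc3ccc(OC)cc3)c21 | intermediate
15 | 1-fluoro-3-methoxy-5-methylbenzene | COc1cc(C)cc(F)c1 | starting material
16 | 2-fluoro-6-methoxy-4-methylphenyllithium | COc1cc(C)cc(F)c1[Li] | intermediate
17 | 2-fluoro-6-methoxy-4-methylbenzaldehyde | COc1cc(C)cc(F)c1C=O | intermediate
18 | 2-(dimethoxymethyl)-1-fluoro-3-methoxy-5-methylbenzene | COc1cc(C)cc(F)c1C(OC)OC | intermediate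
19 | aryllithium from 18 (lithium between fluorine and methyl) | COc1cc(C)c([Li])c(F)c1C(OC)OC | intermediate
20 | allyl 3-(dimethoxymethyl)-2-fluoro-4-methoxy-6-methylbenzoate | C=CCOC(=O)c1c(C)cc(OC)c(C(OC)OC)c1F | intermediate
21 | allyl 2-fluoro-3-formyl-4-methoxy-6-methylbenzoate | C=CCOC(=O)c1c(C)cc(OC)c(C=O)c1F | intermediate
22 | diaryl ether, ketal, formyl | COC1(OC)[C@H](OCc2ccccc2)c2c(Oc3c(C=O)c(OC)cc(C)c3C(=O)OCC=C)c(OCc3ccc(OC)cc3)cc(OCc3ccc(OC)cc3)c21 | intermediate
23 | diaryl ether, ketal, hydroxymethyl | COC1(OC)[C@H](OCc2ccccc2)c2c(Oc3c(CO)c(OC)cc(C)c3C(=O)OCC=C)c(OCc3ccc(OC)cc3)cc(OCc3ccc(OC)cc3)c21 | intermediate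
24 | (R)-2-benzyloxybenzocyclobutenone, precursor of the key step | O=C1[C@H](OCc2ccccc2)c2c(Oc3c(CO)c(OC)cc(C)c3C(=O)OCC=C)c(OCc3ccc(OC)cc3)cc(OCc3ccc(OC)cc3)c21 | intermediate
25 | Criegee adduct of 24 and mCPBA | OC1(OOC(=O)c2cccc(Cl)c2)[C@H](OCc2ccccc2)c2c(Oc3c(CO)c(OC)cc(C)c3C(=O)OCC=C)c(OCc3ccc(OC)cc3)cc(OCc3ccc(OC)cc3)c21 | intermediate
26 | (S)-3-benzyloxyphthalide, product of the key step | O=C1O[C@H](OCc2ccccc2)c2c(Oc3c(CO)c(OC)cc(C)c3C(=O)OCC=C)c(OCc3ccc(OC)cc3)cc(OCc3ccc(OC)cc3)c21 | intermediate
27 | (S)-3-benzyloxyphthalide, ring A formyl | O=C1O[C@H](OCc2ccccc2)c2c(Oc3c(C=O)c(OC)cc(C)c3C(=O)OCC=C)c(OCc3ccc(OC)cc3)cc(OCc3ccc(OC)cc3)c21 | intermediate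
28 | (S)-3-benzyloxy-5,7-dihydroxyphthalide allyl ester | O=C1O[C@H](OCc2ccccc2)c2c(Oc3c(C=O)c(OC)cc(C)c3C(=O)OCC=C)c(O)cc(O)c21 | intermediate
29 | (S)-hydroxy acid | O=C1O[C@H](OCc2ccccc2)c2c(Oc3c(C=O)c(OC)cc(C)c3C(O)=O)c(O)cc(O)c21 | intermediate
30 | (S)-O-benzyl lactol ether of the target | COc1cc(C)c2c(c1C=O)Oc1c(cc(O)c3c1[C@@H](OCc1ccccc1)OC3=O)OC2=O | intermediate
31 | CNP0216483.1, (S)-lactol | COc1cc(C)c2c(c1C=O)Oc1c(cc(O)c3c1[C@@H](O)OC3=O)OC2=O | target

Total step count: 19. Longest linear sequence: 16 (steps 1 to 8 and 12 to 19). Steps 9 to 11 form the ring A branch.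

Steps most likely to fail

Step 14. The arene carbon attached to C1, enriched by an ortho and a para PMB-oxy donor, may migrate in place of C2. Alternatively, peracid addition to the donor-deactivated ketone may be slow enough for oxidation of the allyl group or of the electron-rich rings to intervene. The fallback sets out from 22 and comes back at 30, and it closes ring C before the ring expansion. The oxygen para to the unwanted migrating carbon is then an acyloxy group, and a free C6 hydroxyl hydrogen-bonds to the ketone.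
- DDQ gives the diphenol ketal F1.
- Pd(PPh3)4 with N-methylaniline gives the acid F2.
- Carbodiimide lactonisation gives the depsidone ketal F3.
- NaBH4 gives the benzylic alcohol F4.
- Dilute HCl unmasks the depsidone-fused benzocyclobutenone F5.
- Buffered mCPBA gives the phthalide F6.
- MnO2 restores the formyl group to reach 30.

Step 3. Butyllithium may strip trimethylsilyl groups from 4 or add to the aryne faster than the crowded alkene does. The one-pot exchange of three silyl groups for a ketal may also stall at the hydroxy ketone stage. The fallback sets out from 3 and comes back at 7.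
- The sturdier ketene silyl acetal 1,2-bis(tert-butyldimethylsilyloxy)-1-methoxyethene F7 is made from methyl (tert-butyldimethylsilyloxy)acetate with LDA and TBSCl.
- F7 is used in the cycloaddition, and the mixed silyl methyl ketal F8 is isolated.
- HF·pyridine then gives rac-2-hydroxy-4,6-bis(PMB-oxy)benzocyclobutenone F9.
- F9 is ketalised in a separate operation with MeOTMS and catalytic TMSOTf, followed by mild methanolysis, to 7.

Step 19. Three things may go wrong: over-reduction of the ring A formyl group, hydrogenolysis of a C3–O bond of ring D, and epimerisation of the freed lactol by ring–chain tautomerism on the catalyst support. The fallback sets out from 30 and comes back at 31.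
- It uses oxidative debenzylation with DDQ under green-light irradiation in wet CH2Cl2.
- DDQ abstracts hydride from the benzyl CH2, and the resulting oxocarbenium ion is hydrolysed.
- The cleavage again takes place away from the acetal carbon, and neither hydrogen nor metal is present.
- No new compound arises (F0).

Further compounds
F1 | step 14 | diphenol ketal (22 without PMB groups) | COC1(OC)[C@H](OCc2ccccc2)c2c(Oc3c(C=O)c(OC)cc(C)c3C(=O)OCC=C)c(O)cc(O)c21
F2 | step 14 | diphenol ketal acid | COC1(OC)[C@H](OCc2ccccc2)c2c(Oc3c(C=O)c(OC)cc(C)c3C(O)=O)c(O)cc(O)c21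
F3 | step 14 | depsidone ketal, formyl | COc1cc(C)c2c(c1C=O)Oc1c(cc(O)c3c1[C@@H](OCc1ccccc1)C3(OC)OC)OC2=O
F4 | step 14 | depsidone ketal, hydroxymethyl | COc1cc(C)c2c(c1CO)Oc1c(cc(O)c3c1[C@@H](OCc1ccccc1)C3(OC)OC)OC2=O
F5 | step 14 | depsidone-fused (R)-2-benzyloxybenzocyclobutenone | COc1cc(C)c2c(c1CO)Oc1c(cc(O)c3c1[C@@H](OCc1ccccc1)C3=O)OC2=O
F6 | step 14 | depsidone-fused (S)-3-benzyloxyphthalide, hydroxymethyl | COc1cc(C)c2c(c1CO)Oc1c(cc(O)c3c1[C@@H](OCc1ccccc1)OC3=O)OC2=O
F7 | step 3 | 1,2-bis(tert-butyldimethylsilyloxy)-1-methoxyethene | COC(=CO[Si](C)(C)C(C)(C)C)O[Si](C)(C)C(C)(C)C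
F8 | step 3 | rac-1-methoxy-1,2-bis(tert-butyldimethylsilyloxy)-4,6-bis(PMB-oxy)benzocyclobutene | COC1(O[Si](C)(C)C(C)(C)C)C(O[Si](C)(C)C(C)(C)C)c2cc(OCc3ccc(OC)cc3)cc(OCc3ccc(OC)cc3)c21
F9 | step 3 | rac-2-hydroxy-4,6-bis(PMB-oxy)benzocyclobutenone | O=C1C(O)c2cc(OCc3ccc(OC)cc3)cc(OCc3ccc(OC)cc3)c21
F0 | step 19 | none | none
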